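The numbers in the tables are simulated for substances that don't exist, and the scatter is random.

| flask | starting material | coupling partner | time |
|---|---|---|---|
| west | 0.300 M | 0.300 M |  |
| north-west | 0.150 M | 0.150 M |  |
| south-east | 0.150 M | 0.300 M |  |
| east | 0.0460 M | 0.300 M | 13 h |

| run | time / h | [product] / M |
|---|---|---|
| west run | 2.6 | 0.0798 |
| west run | 5.2 | 0.1125 |
| west run | 7.8 | 0.1331 |
| west run | 10 | 0.1416 |
| west run | 13 | 0.1461 |
| north-west run | 2.6 | 0.0203 |
| north-west run | 5.2 | 0.0334 |
| north-west run | 7.8 | 0.0374 |
| north-west run | 10 | 0.0409 |
| north-west run | 13 | 0.0411 |
| south-east run | 2.6 | 0.0419 |
| south-east run | 5.2 | 0.0647 |
| south-east run | 7.8 | 0.0773 |
| south-east run | 10 | 0.0852 |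
| south-east run | 13 | 0.0933 |

(each reading ± 0.002 M)

- Overall: starting material + coupling partner -> product.
- Constant volume, constant temperature.
- Readings of a species count what is bound in complexes too.
- An order is taken over about fifteen percent of the charge, up and down.

- apparent order in [coupling partner] of the starting rate, round the charge of the west run (the rate where two percent of its starting material have turned into product)
- apparent order in [starting material] of the starting rate, round the charge of the west run (the rate where two percent of its starting material have turned into product) (one fixed amount of product, the same in the runs compared)
- product in the east run at 13 h, as a share of the starting material charged

- Starting material was left over in the west run at 13 h, 0.154 M of the 0.300 M charged, yet the last two readings there differed by 0.00450 M, so I stopped asking how fast each run went and asked how far its charge had been carried.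
- In the west run at 13 h the natural log of [starting material] charged over [starting material] remaining read 0.667; this dimensionless number, the rate of product divided by [starting material] and summed over the run, I call the exposure, the running total of a pseudo-first-order rate constant, and the share of the charge turned follows from it without any clock.
- At 2.6 h the exposure read 0.309 in the west run and 0.328 in the south-east run, which I read, as an average over that first stretch and not as a starting rate, as order 0.917 in [starting material]; the north-west run read 0.145, which against the south-east run gave me, on the same footing, order 1.17 in [coupling partner].
- One number was not enough at 13 h: the south-east run read 0.973, more than the west run, and the north-west run, with the west run's one-to-one ratio of charges, read 0.320, less than the west run.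
- So I held [coupling partner] at the 0.300 M of the east run and drew a straight line through the exposures of the west and south-east runs at 13 h, which share that charge of coupling partner, to 0.0460 M of starting material, which gave me an estimated exposure of 1.18 and a share of 69.3 %.
- The forecast gave orders of 1.05 in [coupling partner] and 1 in [starting material] and 78 % for the east run, higher than my share, holding that “excess coupling partner protects it”.
- The east run gave 68.9 % at 13 h, with orders of 1.2 and 1.0.

    2 coupling partner ⇌ reagent dimer, settled at all times (16.20 /M)
    starting material + reagent dimer → product + coupling partner (1.476 /M/h)
    coupling partner → lost reagent (0.2207 /h)

- The reaction of coupling partner to lost reagent moves the readings by 11 times the scatter, root mean square, and the east run's exposure came to 1.17; an exposure of 0.693 stood in the south-east run at 6.95 h and in the west run at 17.4 h, 2.50 times as long.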